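**Strategy.** The dihydropyran (C1, O2, C3, C4, C5, C9) is the cyclic enol-hemiacetal of a 1,5-dialdehyde: C1 and C3 are both aldehyde-level carbons bridged by C9–C5–C4. It is therefore closed last, on a finished cyclopentene, by a de Mayo photoannulation. The enol of triformylmethane adds [2+2] across C5=C9 of an enantiopure cyclopentene that already carries O7, the C8 carbinol and C10. The strained cyclobutanol opens by retro-aldol and the liberated enol recloses on the C1 aldehyde. One operation forms C5–C4, C9–C1 and O2–C1, sets C5, C9 and C1, and installs C11 as a formyl group that is reduced at the very end.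

Key step: step 7

Remark: iridoid numbering is used (C1 acetal carbon, O2, C3=C4, C5/C9 ring fusion, C6, C7, C8; C10 = CH2OH on C8, C11 = CH2OH on C4). Lactol 14 is drawn as its 1β-anomer; a minor anomer would equilibrate through 13 during step 8.

**Step 1**
Reactants: 1 cyclopent-2-en-1-one; 2 formaldehyde (37% aqueous)
Product: 3 2-(hydroxymethyl)cyclopent-2-en-1-one
Conditions: aq. HCHO, PBu3 (10 mol%), CHCl3/MeOH, rt
Reagents that add atoms: none
Why: Morita–Baylis–Hillman reaction: the phosphine adds to the enone, the resulting enolate is hydroxymethylated at the α-carbon and the catalyst is expelled; no stereocentre is formed.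

**Step 2**
Reactants: 3 2-(hydroxymethyl)cyclopent-2-en-1-one
Product: 4 2-{[(triisopropylsilyl)oxy]methyl}cyclopent-2-en-1-one
Conditions: TIPSCl, imidazole, DMAP (cat.), CH2Cl2, 0 °C → rt
Reagents that add atoms: triisopropylsilyl chloride (TIPSCl), CC(C)[Si](Cl)(C(C)C)C(C)C
Why: Standard silylation of the unhindered primary alcohol; the bulky group later enlarges the alkenyl side of the ketone and shields one ring face.

**Step 3**
Reactants: 4 2-{[(triisopropylsilyl)oxy]methyl}cyclopent-2-en-1-one
Product: 5 (S)-2-{[(triisopropylsilyl)oxy]methyl}cyclopent-2-en-1-ol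
Conditions: (R)-Me-CBS (10 mol%), BH3·SMe2, THF, −20 °C; MeOH quench
Reagents that add atoms: none
Why: Corey–Bakshi–Shibata reduction in which the α-substituted alkenyl carbon acts as the large group and CH2 as the small one, so the (R)-catalyst should deliver hydride to give the (S)-carbinol, the future C7.

**Step 4**
Reactants: 5 (S)-2-{[(triisopropylsilyl)oxy]methyl}cyclopent-2-en-1-ol
Product: 6 (S)-1-(triethylsilyloxy)-2-{[(triisopropylsilyl)oxy]methyl}cyclopent-2-ene
Conditions: TESCl, imidazole, CH2Cl2, 0 °C
Reagents that add atoms: triethylsilyl chloride (TESCl), CC[Si](Cl)(CC)CC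
Why: Silylation of the secondary allylic alcohol with a group that directs step 5 sterically and is later removable in the presence of the primary TIPS ether.

**Step 5**
Reactants: 6 (S)-1-(triethylsilyloxy)-2-{[(triisopropylsilyl)oxy]methyl}cyclopent-2-ene
Product: 7 (1S,2S,5S)-2-(triethylsilyloxy)-1-{[(triisopropylsilyl)oxy]methyl}-6-oxabicyclo[3.1.0]hexane (epoxide oxygen trans to OTES)
Conditions: mCPBA, CH2Cl2, 0 °C
Reagents that add atoms: meta-chloroperbenzoic acid (mCPBA), OOC(=O)c1cccc(Cl)c1
Why: Prilezhaev epoxidation of the only alkene, which should occur anti to the allylic OTES group (held pseudo-axial by A1,2 strain with the CH2OTIPS arm), placing the future C8 oxygen trans to O7.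

**Step 6**
Reactants: 7 the trans-epoxide
Product: 10 (1R,5S)-5-(triethylsilyloxy)-1-{[(triisopropylsilyl)oxy]methyl}cyclopent-2-en-1-ol, via hydroxy selenide 8 (not isolated), via selenoxide 9 (not isolated)
Conditions: (PhSe)2, NaBH4, EtOH, rt → reflux; then THF, 30% H2O2, pyridine, 0 °C → rt
Reagents that add atoms: diphenyl diselenide, c1ccc(cc1)[Se][Se]c1ccccc1, and hydrogen peroxide, OO (their atoms reside in 8 and 9 only; 10 keeps none)
Why: Epoxide-to-allylic-alcohol transposition by selenolate opening and selenoxide syn-elimination: PhSe− attacks the secondary epoxide carbon with inversion, and the selenoxide can only eliminate toward the ring CH2 because the carbinol carbon bears no hydrogen, which gives the C5=C9 alkene while the C8 configuration from step 5 is retained.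

**Step 7**
Reactants: 10 (1R,5S)-5-(triethylsilyloxy)-1-{[(triisopropylsilyl)oxy]methyl}cyclopent-2-en-1-ol; 11 triformylmethane
Product: 14 (1R,4aS,6S,7R,7aS)-1,7-dihydroxy-6-(triethylsilyloxy)-7-[(triisopropylsilyloxy)methyl]-1,4a,5,6,7,7a-hexahydrocyclopenta[c]pyran-4-carbaldehyde, via cyclobutanol photoadduct 12 (not isolated), via enol dialdehyde 13 (not isolated)
Conditions: 11 (3 equiv), hν (medium-pressure Hg lamp, Vycor filter), degassed MeCN, 0 °C; then rt in the dark
Reagents that add atoms: none
Why: De Mayo reaction: the excited hydrogen-bonded enol of 11 adds [2+2] across C5=C9 to give cyclobutanol 12, whose β-hydroxy-aldehyde unit undergoes strain-driven retro-aldol cleavage of the C1–C4 bond to enol dialdehyde 13, and the enol oxygen then adds to the C1 aldehyde to give 14. The closest known reaction type is the photoannulation of diformylacetate-type enols onto cyclopentenes to give iridoid enol-lactols. The transient cyclobutane closes by [2+2] photocycloaddition and the pyran closes by 6-exo-trig hemiacetalisation (O2 onto C1=O), so the pyran is the last ring of the skeleton to form. C5 and C9 are set together: the cycloaddition is necessarily cis and should occur on the face of the free tertiary OH, anti to the CH2OTIPS and OTES groups, so both new C–C bonds end up trans to C10 and O7; C1 is set under thermodynamic control, the lactol OH taking the pseudo-axial position on the convex face (anomeric effect). The step needs head-to-tail regiochemistry (C4 to C5, C1 to C9), which the substrate should secure sterically because the fully substituted C(CHO)2 terminus avoids the alkene carbon next to the quaternary C8. Both formyl groups on C4 are identical, so no constitutional choice arises after ring opening.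

**Step 8**
Reactants: 14 the lactol aldehyde; 15 3-methylbutanoic (isovaleric) anhydride
Product: 16 (1S,4aS,6S,7R,7aS)-4-formyl-7-hydroxy-6-(triethylsilyloxy)-7-[(triisopropylsilyloxy)methyl]-1,4a,5,6,7,7a-hexahydrocyclopenta[c]pyran-1-yl 3-methylbutanoate
Conditions: 15 (1.5 equiv), Et3N, DMAP (10 mol%), CH2Cl2, −20 → 0 °C
Reagents that add atoms: none
Why: DMAP-catalysed acylation of the only acylable hydroxyl (the tertiary C8 OH is inert here); the lactol equilibrates through 13 and should be acylated on the convex face to give the pseudo-axial 1β-ester, trans to the C9–C8 bond and favoured by the anomeric effect.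

**Step 9**
Reactants: 16 the C1 isovalerate
Product: 17 (1S,4aS,6S,7R,7aS)-4-formyl-6,7-dihydroxy-7-[(triisopropylsilyloxy)methyl]-1,4a,5,6,7,7a-hexahydrocyclopenta[c]pyran-1-yl 3-methylbutanoate
Conditions: HF·pyridine, pyridine, THF, 0 °C
Reagents that add atoms: none
Why: Chemoselective desilylation: under buffered HF the triethylsilyl ether should be cleaved far faster than the primary triisopropylsilyl ether, and the acylal and the push–pull enal tolerate the weakly acidic medium.

**Step 10**
Reactants: 18 (E)-p-coumaric acid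
Product: 20 (E)-3-[4-(tert-butyldimethylsilyloxy)phenyl]acrylic acid, via bis-silylated coumarate 19 (not isolated)
Conditions: TBSCl (2.4 equiv), imidazole, DMF, rt; then THF/H2O/AcOH, rt
Reagents that add atoms: tert-butyldimethylsilyl chloride (TBSCl), CC(C)(C)[Si](C)(C)Cl
Why: Exhaustive silylation followed by selective hydrolysis of the labile silyl ester in the same flask leaves the phenol protected and the acid free; the E-alkene is untouched.

**Step 11**
Reactants: 17 the C7 alcohol; 20 (E)-3-[4-(tert-butyldimethylsilyloxy)phenyl]acrylic acid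
Product: 22 (1S,4aS,6S,7R,7aS)-4-formyl-7-hydroxy-1-(3-methylbutanoyloxy)-7-[(triisopropylsilyloxy)methyl]-1,4a,5,6,7,7a-hexahydrocyclopenta[c]pyran-6-yl (E)-3-[4-(tert-butyldimethylsilyloxy)phenyl]acrylate, via mixed anhydride 21 (not isolated)
Conditions: 20, 2,4,6-trichlorobenzoyl chloride, Et3N, toluene, rt; then 17, DMAP, toluene, rt → 40 °C
Reagents that add atoms: 2,4,6-trichlorobenzoyl chloride, O=C(Cl)c1c(Cl)cc(Cl)cc1Cl (its acyl group resides in 21 only; 22 keeps none)
Why: Yamaguchi esterification, chosen because mixed-anhydride/DMAP acyl transfer copes with the hindered secondary C7 hydroxyl next to the quaternary C8 while the tertiary OH does not react; no stereocentre is affected.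

**Step 12**
Reactants: 22 the fully acylated bis-silyl ether
Product: 23 (1S,4aS,6S,7R,7aS)-4-formyl-7-hydroxy-7-(hydroxymethyl)-1-(3-methylbutanoyloxy)-1,4a,5,6,7,7a-hexahydrocyclopenta[c]pyran-6-yl (E)-3-(4-hydroxyphenyl)acrylate
Conditions: HF·pyridine (excess), pyridine, THF, 0 °C → rt
Reagents that add atoms: none
Why: Fluoride-mediated cleavage of the alkyl TIPS and aryl TBS ethers; with C11 still a formyl group the enol ether is a vinylogous formate and the acylal is deactivated toward ionisation, so the acidic reagent should be tolerated, and O7-to-O10 acyl migration is not expected without base.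

**Step 13**
Reactants: 23 the C11 aldehyde
Product: 24 luzonoid A
Conditions: NaBH4, CeCl3·7H2O, MeOH/THF, −78 → −40 °C; pH 7 buffer
Reagents that add atoms: none
Why: Luche reduction: the β-alkoxy enal is reduced 1,2 to the allylic alcohol, as known for 2-formyl glycals, while the acylal, the cinnamate ester and the enol ether should not be attacked at low temperature; no stereocentre is formed or touched.

**Compound list**

1 | cyclopent-2-en-1-one | O=C1C=CCC1 | starting material
2 | formaldehyde | C=O | starting material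
3 | 2-(hydroxymethyl)cyclopent-2-en-1-one | O=C1CCC=C1CO | intermediate
4 | 2-{[(triisopropylsilyl)oxy]methyl}cyclopent-2-en-1-one | O=C1CCC=C1CO[Si](C(C)C)(C(C)C)C(C)C | intermediate
5 | (S)-2-{[(triisopropylsilyl)oxy]methyl}cyclopent-2-en-1-ol | C1C[C@H](O)C(CO[Si](C(C)C)(C(C)C)C(C)C)=C1 | intermediate
6 | (S)-1-(triethylsilyloxy)-2-{[(triisopropylsilyl)oxy]methyl}cyclopent-2-ene | C1C[C@H](O[Si](CC)(CC)CC)C(CO[Si](C(C)C)(C(C)C)C(C)C)=C1 | intermediate
7 | (1S,2S,5S)-2-(triethylsilyloxy)-1-{[(triisopropylsilyl)oxy]methyl}-6-oxabicyclo[3.1.0]hexane | C1C[C@H](O[Si](CC)(CC)CC)[C@@]2(CO[Si](C(C)C)(C(C)C)C(C)C)O[C@@H]12 | intermediate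
8 | hydroxy selenide: 2-(phenylselanyl)cyclopentan-1-ol from 7, SePh trans to the tertiary OH and cis to CH2OTIPS (not isolated) | C1C[C@H](O[Si](CC)(CC)CC)[C@](O)(CO[Si](C(C)C)(C(C)C)C(C)C)[C@@H]1[Se]c2ccccc2 | intermediate
9 | selenoxide of 8 (not isolated) | C1C[C@H](O[Si](CC)(CC)CC)[C@](O)(CO[Si](C(C)C)(C(C)C)C(C)C)[C@@H]1[Se](=O)c2ccccc2 | intermediate
10 | (1R,5S)-5-(triethylsilyloxy)-1-{[(triisopropylsilyl)oxy]methyl}cyclopent-2-en-1-ol (tertiary OH trans to OTES) | C1C[C@H](O[Si](CC)(CC)CC)[C@](O)(CO[Si](C(C)C)(C(C)C)C(C)C)C=1 | intermediate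
11 | triformylmethane (methanetricarbaldehyde, present as its enol) | O=CC(C=O)C=O | starting material
12 | cyclobutanol photoadduct: cis-fused bicyclo[3.2.0]heptane, C(CHO)2 on C5, CH(OH) on C9, both on the face of the tertiary OH (not isolated) | OC1C(C=O)(C=O)[C@H]2C[C@H](O[Si](CC)(CC)CC)[C@](O)(CO[Si](C(C)C)(C(C)C)C(C)C)[C@@H]12 | intermediate
13 | ring-opened enol dialdehyde: cis-1,2-disubstituted cyclopentane with CHO on C9 and C(CHO)=CHOH on C5 (not isolated) | OC=C(C=O)[C@H]1C[C@H](O[Si](CC)(CC)CC)[C@](O)(CO[Si](C(C)C)(C(C)C)C(C)C)[C@H]1C=O | intermediate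
14 | (1R,4aS,6S,7R,7aS)-1,7-dihydroxy-6-(triethylsilyloxy)-7-[(triisopropylsilyloxy)methyl]-1,4a,5,6,7,7a-hexahydrocyclopenta[c]pyran-4-carbaldehyde | O[C@@H]1OC=C(C=O)[C@H]2C[C@H](O[Si](CC)(CC)CC)[C@](O)(CO[Si](C(C)C)(C(C)C)C(C)C)[C@@H]12 | intermediate
15 | 3-methylbutanoic (isovaleric) anhydride | CC(C)CC(=O)OC(=O)CC(C)C | starting material
16 | (1S,4aS,6S,7R,7aS)-4-formyl-7-hydroxy-6-(triethylsilyloxy)-7-[(triisopropylsilyloxy)methyl]-1,4a,5,6,7,7a-hexahydrocyclopenta[c]pyran-1-yl 3-methylbutanoate | CC(C)CC(=O)O[C@@H]1OC=C(C=O)[C@H]2C[C@H](O[Si](CC)(CC)CC)[C@](O)(CO[Si](C(C)C)(C(C)C)C(C)C)[C@@H]12 | intermediate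
17 | (1S,4aS,6S,7R,7aS)-4-formyl-6,7-dihydroxy-7-[(triisopropylsilyloxy)methyl]-1,4a,5,6,7,7a-hexahydrocyclopenta[c]pyran-1-yl 3-methylbutanoate | CC(C)CC(=O)O[C@@H]1OC=C(C=O)[C@H]2C[C@H](O)[C@](O)(CO[Si](C(C)C)(C(C)C)C(C)C)[C@@H]12 | intermediate
18 | (E)-p-coumaric acid | OC(=O)/C=C/c1ccc(O)cc1 | starting material
19 | tert-butyldimethylsilyl (E)-3-[4-(tert-butyldimethylsilyloxy)phenyl]acrylate (not isolated) | CC(C)(C)[Si](C)(C)OC(=O)/C=C/c1ccc(O[Si](C)(C)C(C)(C)C)cc1 | intermediate
20 | (E)-3-[4-(tert-butyldimethylsilyloxy)phenyl]acrylic acid | OC(=O)/C=C/c1ccc(O[Si](C)(C)C(C)(C)C)cc1 | intermediate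
21 | mixed anhydride of 20 with 2,4,6-trichlorobenzoic acid (not isolated) | O=C(/C=C/c1ccc(O[Si](C)(C)C(C)(C)C)cc1)OC(=O)c1c(Cl)cc(Cl)cc1Cl | intermediate
22 | (1S,4aS,6S,7R,7aS)-4-formyl-7-hydroxy-1-(3-methylbutanoyloxy)-7-[(triisopropylsilyloxy)methyl]-1,4a,5,6,7,7a-hexahydrocyclopenta[c]pyran-6-yl (E)-3-[4-(tert-butyldimethylsilyloxy)phenyl]acrylate | CC(C)CC(=O)O[C@@H]1OC=C(C=O)[C@H]2C[C@H](OC(=O)/C=C/c3ccc(O[Si](C)(C)C(C)(C)C)cc3)[C@](O)(CO[Si](C(C)C)(C(C)C)C(C)C)[C@@H]12 | intermediate
23 | (1S,4aS,6S,7R,7aS)-4-formyl-7-hydroxy-7-(hydroxymethyl)-1-(3-methylbutanoyloxy)-1,4a,5,6,7,7a-hexahydrocyclopenta[c]pyran-6-yl (E)-3-(4-hydroxyphenyl)acrylate | CC(C)CC(=O)O[C@@H]1OC=C(C=O)[C@H]2C[C@H](OC(=O)/C=C/c3ccc(O)cc3)[C@](O)(CO)[C@@H]12 | intermediate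
24 | luzonoid A, (1S,4aS,6S,7R,7aS)-7-hydroxy-4,7-bis(hydroxymethyl)-1-(3-methylbutanoyloxy)-1,4a,5,6,7,7a-hexahydrocyclopenta[c]pyran-6-yl (E)-3-(4-hydroxyphenyl)acrylate | CC(C)CC(=O)O[C@@H]1OC=C(CO)[C@H]2C[C@H](OC(=O)/C=C/c3ccc(O)cc3)[C@](O)(CO)[C@@H]12 | target

**Total step count:** 13
**Longest linear sequence:** 12 (steps 1–9, 11–13; step 10 is a one-step side branch)

**Steps most likely to fail**

Step 7. The strongly acidic tri-aldehyde enol may strip the TES ether or degrade under irradiation (its extra formyl groups open further photochemical channels) before it captures the hindered alkene. The fallback sets out from 10 and comes back at 14. It replaces 11 by the less acidic ester analogue. Commercial methyl 3,3-dimethoxypropanoate would be formylated with methyl formate/NaH to methyl 2-formyl-3,3-dimethoxypropanoate F1, and acidic work-up would give methyl diformylacetate F2, the photopartner with the closest precedent for cyclopentene annulation. The same photoannulation of 10 should then give the lactol methyl ester F3. DIBAL at −78 °C, with the lactol masked as its aluminium alkoxide, would reduce the ester to the lactol allylic alcohol F4. MnO2 would then oxidise the allylic primary alcohol selectively to the enal 14.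

Step 11. Acyl transfer to the hindered C7 hydroxyl may be slow, and the nucleophilic catalyst may then shuttle the activated anomeric isovalerate between oxygens. The fallback sets out from 17 and comes back at 22. It builds the cinnamate on the molecule instead of transferring it. The small, highly reactive acryloyl chloride (iPr2NEt, CH2Cl2, −20 °C, no DMAP) should give the C7 acrylate F5. Cross-metathesis of F5 with commercial 4-(tert-butyldimethylsilyloxy)styrene (Hoveyda–Grubbs II, CH2Cl2, 40 °C) should then give the E-cinnamate 22. The trisubstituted push–pull enol ether is inert to the catalyst.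

Step 13. In the basic borohydride/methanol medium the phenoxide-bearing triol may suffer coumaroyl migration from O7 to the cis primary O10, or methanolysis of the anomeric ester. The fallback sets out from 22 and comes back at 24. It reverses the order of events so that the reduction is done while O10 and the phenol are still silylated. Luche reduction of 22 at −78 °C should give the bis-silylated luzonoid A F6. Its two silyl ethers would then be cleaved with buffered Et3N·3HF in THF/MeCN to give 24.

**Further compounds**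

F1 | step 7 | methyl 2-formyl-3,3-dimethoxypropanoate | COC(=O)C(C=O)C(OC)OC
F2 | step 7 | methyl diformylacetate (methyl 2-formyl-3-oxopropanoate) | COC(=O)C(C=O)C=O
F3 | step 7 | methyl (1R,4aS,6S,7R,7aS)-1,7-dihydroxy-6-(triethylsilyloxy)-7-[(triisopropylsilyloxy)methyl]-1,4a,5,6,7,7a-hexahydrocyclopenta[c]pyran-4-carboxylate | O[C@@H]1OC=C(C(=O)OC)[C@H]2C[C@H](O[Si](CC)(CC)CC)[C@](O)(CO[Si](C(C)C)(C(C)C)C(C)C)[C@@H]12
F4 | step 7 | (1R,4aS,6S,7R,7aS)-4-(hydroxymethyl)-6-(triethylsilyloxy)-7-[(triisopropylsilyloxy)methyl]-1,4a,5,6,7,7a-hexahydrocyclopenta[c]pyran-1,7-diol | O[C@@H]1OC=C(CO)[C@H]2C[C@H](O[Si](CC)(CC)CC)[C@](O)(CO[Si](C(C)C)(C(C)C)C(C)C)[C@@H]12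
F5 | step 11 | (1S,4aS,6S,7R,7aS)-4-formyl-7-hydroxy-1-(3-methylbutanoyloxy)-7-[(triisopropylsilyloxy)methyl]-1,4a,5,6,7,7a-hexahydrocyclopenta[c]pyran-6-yl acrylate | CC(C)CC(=O)O[C@@H]1OC=C(C=O)[C@H]2C[C@H](OC(=O)C=C)[C@](O)(CO[Si](C(C)C)(C(C)C)C(C)C)[C@@H]12
F6 | step 13 | bis-silylated luzonoid A (10-O-TIPS, phenol O-TBS) | CC(C)CC(=O)O[C@@H]1OC=C(CO)[C@H]2C[C@H](OC(=O)/C=C/c3ccc(O[Si](C)(C)C(C)(C)C)cc3)[C@](O)(CO[Si](C(C)C)(C(C)C)C(C)C)[C@@H]12
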